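The rate constants come from no measurement.

A reading at 12 s in the west flask, or at 15 s in the south-west flask, catches the run partway, so the ring in hand is the ring constant times the time times the average free starting material up to that moment.

| flask | starting material | protic impurity | time |
|---|---|---|---|
| west | 10 mM | 3.00 mM | 12 s |
| south-west | 10 mM | 3.00 mM | 15 s |

    starting material ⇌ dormant form (K1 = 0.92, k1 = 0.039 s⁻¹)
    starting material → ring (k2 = 0.052 s⁻¹)
    starting material + protic impurity → quenched substrate (k3 = 48 M⁻¹ s⁻¹)
    2 starting material → open dimer (k4 = 0.71 M⁻¹ s⁻¹)
    starting material + open dimer → open trimer (k5 = 14 M⁻¹ s⁻¹)

1. which of the two there is more of at the end, counted by the starting material in each, west (ring / open dimer)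
2. which of the two there is more of at the end, counted by the starting material in each, south-west (ring / open dimer)
3. ring at the end, in percent of the starting material charged, west
4. ring at the end, in percent of the starting material charged, south-west

- percentages count the starting material that a species holds: one open dimer counts as two
- percentages count the starting material that a species holds: one open trimer counts as three
- a doubled species enters its step squared and goes two at a time
- run time (west): 12 s

My colleague and I reckon that average differently. I take the protic impurity, the limiting reagent of the quench, off the charge before anything else counts, because at full charge it falls at 0.480 s⁻¹, faster than the rate L = 0.0910 s⁻¹ with which ring closure and the forward step to the dormant form draw on starting material. That leaves a share f = 70.0%, decaying at L with no return from the dormant form. The mean of such a decay over a time t is f times the part decayed, divided by Lt, which in west comes to 42.6%. This M, the share of the charge standing free on average over the run, gives west 26.6% of ring, and south-west, with M at 38.2%, gives 29.8%. The gradual quench and the missing return both pull M down, while the draw to open dimer, which I leave out, is slower than L even at full charge, so I expect the flasks somewhat above these figures.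

My colleague treats starting material and dormant form as one balanced pool, free to 52.1%, which gives west 19.4% of ring. I object that the exchange needs 12.3 s to relax, about as long as the west reading. We agree on the choice: ring closure at 0.052 s⁻¹ is faster than dimerisation at 0.0142 s⁻¹ even at full charge, so west gives ring and south-west ring.

The forecast, on my side of the dispute but higher than my figures, gives ring in west and ring in south-west, with 28.7% and 32% of ring, from “a rough hand integration”.

West stands at 28.5% of ring against 2.70% as open dimer, and south-west at 31.7% against 2.65%, each closer to my figure than to my colleague's reckoning. His pool comes nearer at long standing: at 120 s west holds 59.7% of ring, where his view gives 67.3% and mine 40.0%. Read back, the west ring puts M at 45.7%, above my 42.6%. With 0.75 mM of protic impurity in the west recipe, M becomes 56.3%, which gives 35.1%, and that flask holds 34.8% of ring.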